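Everything rests on excising C3 of ring C. This carbon bears only an oxygen substituent and sits alone between C2 (bonded to O1 and ring B) and the C4 carbonyl, so deleting it contracts the pyranone to the furan of a 2-aryl-3-oxybenzofuran. Forward, dibromocarbene is delivered to the furan double bond of silyl ether 4 and the strained adduct unzips: one operation makes C2–C3 and C3–C4, enlarges the furan to ring C, frees the C4 ketone and leaves on C3 a bromine later traded for methoxy. Precursor 4 is a 4,6-dimethoxybenzofuran with OTBS at C3 and 4-benzyloxyphenyl at C2; benzyl stands in for the carbene-sensitive prenyl group.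

Key step: step 3

Remark: the target has no stereocentre and no stereogenic alkene, so nothing needs stereocontrol; 3 and 6 are racemic and lose their stereocentres within the route. Chromenones carry flavone numbering (ring A benzo, ring C pyranone, ring B the primed 2-aryl group); the five-membered precursors carry benzofuran numbering.

Step 1
Reactants: 1 4,6-dimethoxy-1-benzofuran-3(2H)-one; 2 1-(benzyloxy)-4-bromobenzene
Product: 3 rac-2-[4-(benzyloxy)phenyl]-4,6-dimethoxy-1-benzofuran-3(2H)-one
Conditions: Pd(OAc)2 (3 mol %), XPhos (6 mol %), NaOtBu (2.2 equiv), degassed toluene, 80 °C, Ar; then aq NH4Cl under Ar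
Reagents that add atoms: none
Why: Buchwald–Hartwig–Miura ketone α-arylation, in which zerovalent palladium formed in situ inserts into the C–Br bond of 2, the sodium enolate of 1 replaces bromide on the metal and reductive elimination from the bulky-phosphine complex makes the C2–aryl bond, after which the more acidic product rests as its hindered aromatic 3-oxidobenzofuran salt and resists a second arylation; the new C2 stereocentre forms racemic and is erased in step 2.

Step 2
Reactants: 3 rac-2-[4-(benzyloxy)phenyl]-4,6-dimethoxy-1-benzofuran-3(2H)-one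
Product: 4 {[2-(4-benzyloxyphenyl)-4,6-dimethoxy-1-benzofuran-3-yl]oxy}(tert-butyl)dimethylsilane
Conditions: TBSOTf (1.3 equiv), Et3N (2.5 equiv), CH2Cl2, 0 °C to rt; cold aq NaHCO3, Et3N-deactivated silica
Reagents that add atoms: tert-butyldimethylsilyl trifluoromethanesulfonate, CC(C)(C)[Si](C)(C)OS(=O)(=O)C(F)(F)F
Why: Soft enolisation with O-silylation (silyl enol ether formation), in which Et3N removes the doubly activated C2–H once the ketone oxygen is silylated, aromatisation to the benzofuran makes the O-silyl isomer the sink and erases the C2 stereocentre, and the tert-butyl group on silicon shields it from tert-butoxide in step 3.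

Step 3
Reactants: 4 {[2-(4-benzyloxyphenyl)-4,6-dimethoxy-1-benzofuran-3-yl]oxy}(tert-butyl)dimethylsilane; 5 bromoform
Product: 8 2-[4-(benzyloxy)phenyl]-3-bromo-5,7-dimethoxy-4H-chromen-4-one, via dibromocyclopropane adduct 6 (not isolated), via silyloxychromenylium bromide 7 (not isolated)
Conditions: CHBr3 (3 equiv), KOtBu (4 equiv, added in portions to 4 and CHBr3), toluene–hexane, −30 °C to rt; then 1 M HCl, THF, rt
Reagents that add atoms: none
Why: tert-Butoxide deprotonates 5, the tribromomethyl anion sheds bromide, and the resulting electrophilic singlet CBr2 is taken up in a single cheletropic (2+1) event by the furan π-bond of 4 to give the fused adduct 6. Ionisation of the endo C–Br bond of 6 goes hand in hand with disrotatory scission of the bond shared by the two small rings (cyclopropyl-to-allyl cation opening, two electrons), which gives the aromatic benzopyrylium ion 7 with its charge spread over O1, the silyloxy oxygen and the 4-benzyloxyphenyl group; bromide, tert-butoxide or the acidic work-up then takes silicon away and uncovers the C4 ketone of 8. The closest known reaction types are the dihalocarbene one-carbon ring expansion of cyclic silyl enol ethers to 2-halo enones (1-indanone silyl enol ethers to 2-halo-1-naphthols being the carbocyclic counterpart) and the Ciamician–Dennstedt expansion of indoles and related benzo-fused heteroles, and 4 unites both substrate types in one new molecule. Ring C is thus closed by ring enlargement and not by cyclisation, the bicyclo[3.1.0] unit of 6 becoming the six-membered pyranone when its zero-atom bridge breaks. No stereocentre survives, since the two in 6 are cis by geometric necessity, racemic, and both turn sp2 in 7. What must be controlled is the site of carbene attack (furan bond against three benzene rings and the benzylic C–H bonds), and this is secured by the two oxygens and the donor aryl group, which make this alkene by far the most nucleophilic π-bond, and by postponing the prenyl alkene to the last step.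

Step 4
Reactants: 8 2-[4-(benzyloxy)phenyl]-3-bromo-5,7-dimethoxy-4H-chromen-4-one
Product: 9 2-[4-(benzyloxy)phenyl]-3,5,7-trimethoxy-4H-chromen-4-one
Conditions: NaOMe (5 equiv, 25 wt % in MeOH), CuBr (0.3 equiv), DMF, 100 °C, Ar
Reagents that add atoms: sodium methoxide, [Na+].[O-]C
Why: Ullmann-type copper-mediated methoxylation of a C(sp2)–Br bond, a method in regular use for exchanging ring bromines of flavones for methoxy, in which a methoxycuprate of monovalent copper engages the C3–Br bond by oxidative addition and reductive elimination while the three donor oxygens on rings A and B lower the electrophilicity of C2 enough for ring C to withstand methoxide.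

Step 5
Reactants: 9 2-[4-(benzyloxy)phenyl]-3,5,7-trimethoxy-4H-chromen-4-one
Product: 10 5-hydroxy-2-(4-hydroxyphenyl)-3,7-dimethoxy-4H-chromen-4-one (kumatakenin)
Conditions: BCl3 (4 equiv, 1 M in CH2Cl2), C6HMe5 (3 equiv), CH2Cl2, −78 to 0 °C; then H2O
Reagents that add atoms: none
Why: Lewis-acid ether cleavage under chelation control, in which BCl3 bound to the C4 carbonyl closes a six-membered O–B–O chelate with the peri 5-oxygen so that chloride removes only that methyl group, the benzyl ether ionises already in the cold and its cation is caught by pentamethylbenzene in a Friedel–Crafts alkylation instead of attacking ring A, and the 3- and 7-methyl ethers, which cannot form such a six-membered chelate, should stay intact at or below 0 °C.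

Step 6
Reactants: 10 5-hydroxy-2-(4-hydroxyphenyl)-3,7-dimethoxy-4H-chromen-4-one; 11 prenyl bromide (1-bromo-3-methylbut-2-ene)
Product: 12 5-hydroxy-3,7-dimethoxy-2-{4-[(3-methylbut-2-en-1-yl)oxy]phenyl}-4H-chromen-4-one (target)
Conditions: K2CO3 (1.2 equiv), 11 (1.1 equiv), acetone, rt to 40 °C
Reagents that add atoms: none
Why: Williamson ether synthesis with site selectivity from hydrogen bonding, since the 5-OH is tied to the C4 carbonyl and is less acidic and less nucleophilic, so about one equivalent of weak base ionises only the 4'-phenol, which displaces bromide from the primary allylic carbon of 11 by SN2.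

Compound list
1 | 4,6-dimethoxy-1-benzofuran-3(2H)-one | COc1cc(OC)c2c(c1)OCC2=O | starting material
2 | 1-(benzyloxy)-4-bromobenzene | Brc1ccc(OCc2ccccc2)cc1 | starting material
3 | rac-2-[4-(benzyloxy)phenyl]-4,6-dimethoxy-1-benzofuran-3(2H)-one (racemic, C2 labile) | COc1cc(OC)c2c(c1)OC(c1ccc(OCc3ccccc3)cc1)C2=O | intermediate
4 | {[2-(4-benzyloxyphenyl)-4,6-dimethoxy-1-benzofuran-3-yl]oxy}(tert-butyl)dimethylsilane | COc1cc(OC)c2c(O[Si](C)(C)C(C)(C)C)c(-c3ccc(OCc4ccccc4)cc3)oc2c1 | intermediate
5 | bromoform | BrC(Br)Br | starting material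
6 | rac-1a-[4-(benzyloxy)phenyl]-1,1-dibromo-6b-[(tert-butyldimethylsilyl)oxy]-4,6-dimethoxy-1a,6b-dihydro-1H-cyclopropa[b][1]benzofuran (racemic; cis fusion is the only possible one) | COc1cc(OC)c2c(c1)OC1(c3ccc(OCc4ccccc4)cc3)C(Br)(Br)C21O[Si](C)(C)C(C)(C)C | intermediate (not isolated)
7 | 2-[4-(benzyloxy)phenyl]-3-bromo-4-[(tert-butyldimethylsilyl)oxy]-5,7-dimethoxychromenylium bromide | COc1cc(OC)c2c(O[Si](C)(C)C(C)(C)C)c(Br)c(-c3ccc(OCc4ccccc4)cc3)[o+]c2c1.[Br-] | intermediate (not isolated)
8 | 2-[4-(benzyloxy)phenyl]-3-bromo-5,7-dimethoxy-4H-chromen-4-one | COc1cc(OC)c2c(=O)c(Br)c(-c3ccc(OCc4ccccc4)cc3)oc2c1 | intermediate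
9 | 2-[4-(benzyloxy)phenyl]-3,5,7-trimethoxy-4H-chromen-4-one | COc1cc(OC)c2c(=O)c(OC)c(-c3ccc(OCc4ccccc4)cc3)oc2c1 | intermediate
10 | 5-hydroxy-2-(4-hydroxyphenyl)-3,7-dimethoxy-4H-chromen-4-one | COc1cc(O)c2c(=O)c(OC)c(-c3ccc(O)cc3)oc2c1 | intermediate
11 | prenyl bromide (1-bromo-3-methylbut-2-ene) | CC(C)=CCBr | starting material
12 | 5-hydroxy-3,7-dimethoxy-2-{4-[(3-methylbut-2-en-1-yl)oxy]phenyl}-4H-chromen-4-one | COc1cc(O)c2c(=O)c(OC)c(-c3ccc(OCC=C(C)C)cc3)oc2c1 | target

Total step count: 6. Longest linear sequence: 6 steps (1 → 3 → 4 → 8 → 9 → 10 → 12).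

Steps most likely to fail

Step 3 (key step). Three things may go wrong:
- tert-Butoxide strips the silyl group before the carbene arrives.
- The carbene adds too slowly to a tetrasubstituted double bond that is part of an aromatic furan.
- The carbene is diverted into benzylic C–H insertion.

The fallback gives up the ring expansion and assembles ring C by a Baker–Venkataraman acyl shift and cyclodehydration, with C3 and its methoxy group supplied by an ω-methoxyacetophenone. It sets out from 2 and comes back at 9, so it also bypasses step 4. Bromine–lithium exchange on 2 (n-BuLi, THF, −78 °C) and quenching with CO2 would give 4-(benzyloxy)benzoic acid F1. Steglich esterification (EDC·HCl, DMAP, CH2Cl2) with purchased 1-(2-hydroxy-4,6-dimethoxyphenyl)-2-methoxyethan-1-one (COCC(=O)c1c(O)cc(OC)cc1OC) would give 3,5-dimethoxy-2-(methoxyacetyl)phenyl 4-(benzyloxy)benzoate F2. LiN(SiMe3)2 (THF, −78 to 0 °C) would move the aroyl group from oxygen to the α-carbon and give 1-[4-(benzyloxy)phenyl]-3-(2-hydroxy-4,6-dimethoxyphenyl)-2-methoxypropane-1,3-dione F3. TsOH·H2O in toluene at 80 °C would then close ring C with loss of water to 9.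

Step 4. Methoxide may add to C2 in conjugate fashion, open ring C and let the freed phenoxide re-close onto the halogen-bearing carbon (contraction to a five-membered ring). The bromine may also be lost reductively. The fallback avoids any strong oxygen nucleophile by inverting the polarity at C3; it sets out from 8 and comes back at 9. Miyaura borylation (B2pin2, PdCl2(dppf), KOAc, dioxane, 90 °C) would give 2-[4-(benzyloxy)phenyl]-5,7-dimethoxy-3-(4,4,5,5-tetramethyl-1,3,2-dioxaborolan-2-yl)-4H-chromen-4-one F4. Mild oxidation (NaBO3·4H2O, THF–H2O, rt) would give 2-[4-(benzyloxy)phenyl]-3-hydroxy-5,7-dimethoxy-4H-chromen-4-one F5. O-Methylation (MeI, K2CO3, acetone) would deliver 9.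

Step 1. The enolate of 1 may self-condense, arylation may run on to the quaternary stage, or the electron-rich product enolate may be oxidised by traces of air at C2. The fallback silylates first and makes the C2–aryl bond by cross-coupling of a heteroaryl boronate instead of an enolate; it sets out from 1 and comes back at 4, bypassing 3. TBSOTf and Et3N (CH2Cl2, 0 °C) on 1 would give tert-butyl[(4,6-dimethoxy-1-benzofuran-3-yl)oxy]dimethylsilane F6. Iridium-catalysed C–H borylation ([Ir(OMe)(cod)]2, 4,4'-di-tert-butyl-2,2'-bipyridine, B2pin2, THF, 60 °C) at the heteroaryl C2–H would give tert-butyl{[4,6-dimethoxy-2-(4,4,5,5-tetramethyl-1,3,2-dioxaborolan-2-yl)-1-benzofuran-3-yl]oxy}dimethylsilane F7. Suzuki–Miyaura coupling with 2 (Pd(OAc)2, SPhos, K3PO4, THF–H2O, 40 °C) would give 4. Any material that loses silicon there is 3 and re-enters at step 2.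

Further compounds
F1 | step 3 | 4-(benzyloxy)benzoic acid | OC(=O)c1ccc(OCc2ccccc2)cc1
F2 | step 3 | 3,5-dimethoxy-2-(methoxyacetyl)phenyl 4-(benzyloxy)benzoate | COCC(=O)c1c(OC)cc(OC)cc1OC(=O)c1ccc(OCc2ccccc2)cc1
F3 | step 3 | 1-[4-(benzyloxy)phenyl]-3-(2-hydroxy-4,6-dimethoxyphenyl)-2-methoxypropane-1,3-dione (racemic, enolisable) | COC(C(=O)c1ccc(OCc2ccccc2)cc1)C(=O)c1c(O)cc(OC)cc1OC
F4 | step 4 | 2-[4-(benzyloxy)phenyl]-5,7-dimethoxy-3-(4,4,5,5-tetramethyl-1,3,2-dioxaborolan-2-yl)-4H-chromen-4-one | COc1cc(OC)c2c(=O)c(B3OC(C)(C)C(C)(C)O3)c(-c3ccc(OCc4ccccc4)cc3)oc2c1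
F5 | step 4 | 2-[4-(benzyloxy)phenyl]-3-hydroxy-5,7-dimethoxy-4H-chromen-4-one | COc1cc(OC)c2c(=O)c(O)c(-c3ccc(OCc4ccccc4)cc3)oc2c1
F6 | step 1 | tert-butyl[(4,6-dimethoxy-1-benzofuran-3-yl)oxy]dimethylsilane | COc1cc(OC)c2c(O[Si](C)(C)C(C)(C)C)coc2c1
F7 | step 1 | tert-butyl{[4,6-dimethoxy-2-(4,4,5,5-tetramethyl-1,3,2-dioxaborolan-2-yl)-1-benzofuran-3-yl]oxy}dimethylsilane | COc1cc(OC)c2c(O[Si](C)(C)C(C)(C)C)c(B3OC(C)(C)C(C)(C)O3)oc2c1
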